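## Retrosynthetic overview

1. C9'=C10': Wittig reaction of the C27 10'-apo-aldehyde with a C3 formyl ylide; the last step delivers the aldehyde directly.
2. C11'=C12': two-carbon formyl-olefination of the C25 12'-apo-aldehyde.
3. C11=C12: Wittig reaction of a C15 phosphonium salt (ring plus C7–C11) with the symmetrical C10 dialdehyde; the salt comes from the 3-acyloxy ketone and vinyl Grignard reagent.
4. C3–O: direct, face-selective allylic C–H benzoyloxylation of (R)-α-ionone sets 3S; 6R is bought.
5. No ring is formed: the cyclohexene ring comes intact from (R)-α-ionone.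

Assumption: (R)-(+)-α-ionone of ≥98% ee (fermentation-derived natural grade) is bought; the C10 dialdehyde, the aminovinylphosphonate and the formyl ylide are catalogue items.
Assumption: L1 is 2,2'-(propane-2,2-diyl)bis[(4S)-4-(3,5-di-tert-butylphenyl)-4,5-dihydro-1,3-oxazole]; if a first run shows this enantiomer to be the mismatched one, its (4R,4'R) mirror image is used.
Carotenoid numbering is used for positions (C3 carbinol, C6 ring methine, chain C7 to C8'). The target is (3S,6R)-3-hydroxy-8'-apo-ε-caroten-8'-al, with the hydroxyl cis to the side chain. Steps 3–6 are run under argon in dim light.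

## Route

Step 1
Reactants: 1 (R)-α-ionone, (3E)-4-[(1R)-2,6,6-trimethylcyclohex-2-en-1-yl]but-3-en-2-one
Product: 2 (3S,6R)-3-benzoyloxy-α-ionone, (1S,4R)-3,5,5-trimethyl-4-[(1E)-3-oxobut-1-en-1-yl]cyclohex-2-en-1-yl benzoate
Conditions: Cu(MeCN)4PF6 (10 mol %), L1 (12 mol %), (PhSO2)2NF (1.5 equiv), PhCO2H (2 equiv), Li2CO3 (1 equiv), PhCl, 0 °C to rt, Ar
Reagents that add atoms: benzoic acid, OC(=O)c1ccccc1
Why: Proposed new method: monovalent copper/L1 reduces N-fluorobenzenesulfonimide to a copper-bound sulfonimidyl radical that abstracts hydrogen from C3, the only secondary allylic C–H (the C6–H is flanked by the gem-dimethyl carbon and the vinylic methyl, lies near the plane of both π systems and is polarity-mismatched beside the enone), and the C3–C4–C5 allyl radical is captured by divalent copper benzoate to give a trivalent allylcopper benzoate that forms the C3–O bond by reductive elimination at the less substituted terminus on the face chosen by the ligand, syn to the C6 side chain (the pseudo-axial C1 methyl blocks the other face in the envelope with a pseudo-axial side chain), which sets C3 as S and leaves C6 untouched; the closest known reactions are the Kharasch–Sosnovsky allylic acyloxylation and copper/N-fluorobenzenesulfonimide radical-relay allylic and benzylic C–H cyanation and etherification, which have not been shown to give catalyst-controlled diastereoselective C–O coupling on a chiral trisubstituted cyclohexene of this kind.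

Step 2
Reactants: 2 (3S,6R)-3-benzoyloxy-α-ionone; 3 vinylmagnesium bromide
Product: 5 (1S,4R)-4-[(1E)-3-hydroxy-3-methylpenta-1,4-dien-1-yl]-3,5,5-trimethylcyclohex-2-en-1-ol (both C9 epimers), via C3-benzoate carbinol 4 (not isolated)
Conditions: CH2=CHMgBr (4 equiv), THF, −20 °C to rt; then H2O
Reagents that add atoms: none
Why: Grignard 1,2-addition to the methyl ketone (as in ionone-to-vinylionol chemistry) is followed by double addition of the excess reagent to the benzoate, which frees the C3 alkoxide; the new C9 carbinol centre is formed unselectively but becomes sp2 in step 3, and C3 and C6 are not touched.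

Step 3
Reactants: 5 (1S,4R)-4-[(1E)-3-hydroxy-3-methylpenta-1,4-dien-1-yl]-3,5,5-trimethylcyclohex-2-en-1-ol
Product: 6 [(2E,4E)-5-[(1R,4S)-4-hydroxy-2,6,6-trimethylcyclohex-2-en-1-yl]-3-methylpenta-2,4-dien-1-yl]triphenylphosphonium bromide
Conditions: PPh3·HBr (1.05 equiv), CH2Cl2, −10 to 0 °C; crystallise (EtOAc)
Reagents that add atoms: triphenylphosphine hydrobromide, [PH+](c1ccccc1)(c1ccccc1)c1ccccc1.[Br-]
Why: Acid-promoted ionisation of the tertiary bis-allylic carbinol gives a pentadienyl cation that PPh3 captures at the primary terminus (allylic transposition, the standard C15 Wittig salt synthesis) to give the conjugated 9E dienyl salt, while the secondary ring allylic alcohol ionises far more slowly at this temperature in a non-nucleophilic solvent.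

Step 4
Reactants: 6 the C15 phosphonium bromide; 7 (2E,4E,6E)-2,7-dimethylocta-2,4,6-trienedial
Product: 9 (3S,6R)-3-hydroxy-12'-apo-ε-caroten-12'-al, via C15 phosphorane 8 (not isolated)
Conditions: NaOMe (1.05 equiv), CH2Cl2/MeOH, −10 °C to rt, 6 added slowly to 7 (2.5 equiv)
Reagents that add atoms: none
Why: Wittig olefination of the symmetrical dialdehyde stops at the mono-adduct because 7 is in excess and the extended product aldehyde is less electrophilic, and the semi-stabilised polyenyl ylide gives mainly the 11E olefin (the hindered 11Z isomer is minor and removed on crystallisation); no stereocentre is affected.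

Step 5
Reactants: 9 (3S,6R)-3-hydroxy-12'-apo-ε-caroten-12'-al; 10 diethyl [(E)-2-(cyclohexylamino)ethenyl]phosphonate
Product: 12 (3S,6R)-3-hydroxy-10'-apo-ε-caroten-10'-al, via N-cyclohexyl imine 11 (not isolated)
Conditions: 10 (2.5 equiv), NaH (2.4 equiv), THF, 0 °C to rt; then AcOH/NaOAc buffer (pH 4.5), THF/H2O, rt
Reagents that add atoms: water, O
Why: Horner–Wadsworth–Emmons formyl-olefination with the metalated aminovinylphosphonate is E-selective and gives an unsaturated imine that cannot be homologated a second time, and its hydrolysis at pH 4.5 is too mild to ionise the ring allylic alcohol.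

Step 6
Reactants: 12 (3S,6R)-3-hydroxy-10'-apo-ε-caroten-10'-al; 13 2-(triphenylphosphoranylidene)propanal
Product: 14 (3S,6R)-3-hydroxy-8'-apo-ε-caroten-8'-al (CNP0265614.2)
Conditions: 13 (1.5 equiv), toluene, 70 °C
Reagents that add atoms: none
Why: Wittig reaction of a stabilised formyl ylide gives the E trisubstituted enal, and the α-methyl enal product is too unreactive to add a second ylide, so the free aldehyde and free hydroxyl need no protection.

## Compound list

1 | (R)-α-ionone, (3E)-4-[(1R)-2,6,6-trimethylcyclohex-2-en-1-yl]but-3-en-2-one | CC1=CCCC(C)(C)[C@H]1/C=C/C(C)=O | starting material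
2 | (1S,4R)-3,5,5-trimethyl-4-[(1E)-3-oxobut-1-en-1-yl]cyclohex-2-en-1-yl benzoate | CC1=C[C@@H](OC(=O)c2ccccc2)CC(C)(C)[C@H]1/C=C/C(C)=O | intermediate
3 | vinylmagnesium bromide | C=C[Mg]Br | starting material
4 | (1S,4R)-4-[(1E)-3-hydroxy-3-methylpenta-1,4-dien-1-yl]-3,5,5-trimethylcyclohex-2-en-1-yl benzoate (C9 epimers; magnesium alkoxide in the flask) | CC1=C[C@@H](OC(=O)c2ccccc2)CC(C)(C)[C@H]1/C=C/C(C)(O)C=C | intermediate
5 | (1S,4R)-4-[(1E)-3-hydroxy-3-methylpenta-1,4-dien-1-yl]-3,5,5-trimethylcyclohex-2-en-1-ol (C9 epimers) | CC1=C[C@@H](O)CC(C)(C)[C@H]1/C=C/C(C)(O)C=C | intermediate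
6 | [(2E,4E)-5-[(1R,4S)-4-hydroxy-2,6,6-trimethylcyclohex-2-en-1-yl]-3-methylpenta-2,4-dien-1-yl]triphenylphosphonium bromide | CC1=C[C@@H](O)CC(C)(C)[C@H]1/C=C/C(C)=C/C[P+](c1ccccc1)(c1ccccc1)c1ccccc1.[Br-] | intermediate
7 | (2E,4E,6E)-2,7-dimethylocta-2,4,6-trienedial | O=C/C(C)=C/C=C/C=C(\C)C=O | starting material
8 | (1S,4R)-3,5,5-trimethyl-4-[(1E,3E)-3-methyl-5-(triphenylphosphoranylidene)penta-1,3-dien-1-yl]cyclohex-2-en-1-ol | CC1=C[C@@H](O)CC(C)(C)[C@H]1/C=C/C(C)=C/C=P(c1ccccc1)(c1ccccc1)c1ccccc1 | intermediate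
9 | (2E,4E,6E,8E,10E,12E)-13-[(1R,4S)-4-hydroxy-2,6,6-trimethylcyclohex-2-en-1-yl]-2,7,11-trimethyltrideca-2,4,6,8,10,12-hexaenal | CC1=C[C@@H](O)CC(C)(C)[C@H]1/C=C/C(C)=C/C=C/C(C)=C/C=C/C=C(\C)C=O | intermediate
10 | diethyl [(E)-2-(cyclohexylamino)ethenyl]phosphonate | CCOP(=O)(OCC)/C=C/NC1CCCCC1 | starting material
11 | N-cyclohexyl imine of the C27 aldehyde 12 | CC1=C[C@@H](O)CC(C)(C)[C@H]1/C=C/C(C)=C/C=C/C(C)=C/C=C/C=C(C)/C=C/C=NC1CCCCC1 | intermediate
12 | (2E,4E,6E,8E,10E,12E,14E)-15-[(1R,4S)-4-hydroxy-2,6,6-trimethylcyclohex-2-en-1-yl]-4,9,13-trimethylpentadeca-2,4,6,8,10,12,14-heptaenal | CC1=C[C@@H](O)CC(C)(C)[C@H]1/C=C/C(C)=C/C=C/C(C)=C/C=C/C=C(C)/C=C/C=O | intermediate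
13 | 2-(triphenylphosphoranylidene)propanal | CC(C=O)=P(c1ccccc1)(c1ccccc1)c1ccccc1 | starting material
14 | (2E,4E,6E,8E,10E,12E,14E,16E)-17-[(1R,4S)-4-hydroxy-2,6,6-trimethylcyclohex-2-en-1-yl]-2,6,11,15-tetramethylheptadeca-2,4,6,8,10,12,14,16-octaenal | CC1=C[C@@H](O)CC(C)(C)[C@H]1/C=C/C(C)=C/C=C/C(C)=C/C=C/C=C(C)/C=C/C=C(\C)C=O | target

## Step count and risks

Total steps: 6. Longest linear sequence: 6.

Steps most likely to fail:

Step 1 (proposed new method). The risks are low face selectivity at C3, C–O coupling at the tertiary C5 terminus, and hydrogen abstraction at C6, which would erode the bought stereocentre. The fallback uses known chemistry and sets out from 1. Enzymatic C3 hydroxylation of 1, which is regioselective and trans-selective (P450 BM3 variant or Streptomyces whole cells, glucose, buffer pH 7.5, 30 °C), gives trans-(3R,6R)-3-hydroxy-α-ionone F1. Mitsunobu reaction of F1 (PhCO2H, PPh3, diisopropyl azodicarboxylate, THF, 0 °C) forms the C3–O bond with inversion and gives the cis benzoate, so the fallback comes back to the route at compound 2.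

Step 3. The risk is that the acid also ionises the free ring allylic alcohol, which would epimerise C3 or dehydrate the ring. The fallback sets out from 2 and keeps the C3 oxygen acylated through the acid step. Addition of CH2=CHMgBr (1.05 equiv, THF, −78 °C) to the ketone alone gives the benzoate carbinol 4, which is isolated. PPh3·HBr (CH2Cl2, 0 °C) converts 4 into [(2E,4E)-5-[(1R,4S)-4-(benzoyloxy)-2,6,6-trimethylcyclohex-2-en-1-yl]-3-methylpenta-2,4-dien-1-yl]triphenylphosphonium bromide F2, whose allylic ester does not ionise under these conditions. NaOMe gives the benzoate phosphorane F3, which condenses with 7 to the C25 benzoate aldehyde F4. Methanolysis (K2CO3, MeOH, 0 °C) cleaves the ester, and the fallback comes back to the route at compound 9.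

Step 5. The risks are slow hydrolysis of the conjugated imine at pH 4.5 (stronger acid would endanger C3) and quenching of the phosphonate anion by the free hydroxyl. The fallback sets out from 9 and avoids any acidic hydrolysis. Horner–Wadsworth–Emmons reaction with diethyl (cyanomethyl)phosphonate (NaH, THF, 0 °C) gives the C27 nitrile F5, (2E,4E,6E,8E,10E,12E,14E)-15-[(1R,4S)-4-hydroxy-2,6,6-trimethylcyclohex-2-en-1-yl]-4,9,13-trimethylpentadeca-2,4,6,8,10,12,14-heptaenenitrile. Partial reduction with i-Bu2AlH (CH2Cl2, −78 °C; aqueous potassium sodium tartrate work-up) gives the aldehyde, and the fallback comes back to the route at compound 12.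

## Further compounds

F1 | step 1 | (3E)-4-[(1R,4R)-4-hydroxy-2,6,6-trimethylcyclohex-2-en-1-yl]but-3-en-2-one | CC1=C[C@H](O)CC(C)(C)[C@H]1/C=C/C(C)=O
F2 | step 3 | [(2E,4E)-5-[(1R,4S)-4-(benzoyloxy)-2,6,6-trimethylcyclohex-2-en-1-yl]-3-methylpenta-2,4-dien-1-yl]triphenylphosphonium bromide | CC1=C[C@@H](OC(=O)c2ccccc2)CC(C)(C)[C@H]1/C=C/C(C)=C/C[P+](c1ccccc1)(c1ccccc1)c1ccccc1.[Br-]
F3 | step 3 | (1S,4R)-3,5,5-trimethyl-4-[(1E,3E)-3-methyl-5-(triphenylphosphoranylidene)penta-1,3-dien-1-yl]cyclohex-2-en-1-yl benzoate | CC1=C[C@@H](OC(=O)c2ccccc2)CC(C)(C)[C@H]1/C=C/C(C)=C/C=P(c1ccccc1)(c1ccccc1)c1ccccc1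
F4 | step 3 | (1S,4R)-3,5,5-trimethyl-4-[(1E,3E,5E,7E,9E,11E)-3,7,12-trimethyl-13-oxotrideca-1,3,5,7,9,11-hexaen-1-yl]cyclohex-2-en-1-yl benzoate | CC1=C[C@@H](OC(=O)c2ccccc2)CC(C)(C)[C@H]1/C=C/C(C)=C/C=C/C(C)=C/C=C/C=C(\C)C=O
F5 | step 5 | (2E,4E,6E,8E,10E,12E,14E)-15-[(1R,4S)-4-hydroxy-2,6,6-trimethylcyclohex-2-en-1-yl]-4,9,13-trimethylpentadeca-2,4,6,8,10,12,14-heptaenenitrile | CC1=C[C@@H](O)CC(C)(C)[C@H]1/C=C/C(C)=C/C=C/C(C)=C/C=C/C=C(C)/C=C/C#N
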